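**Plan**

1. Retrosynthetic cuts: the O8–angeloyl ester bond; ring A at C5–C6 (6π closure of a dienylketene, back to a 4-acetoxy-4-dienylcyclobutenone); C1–C2 (dienyllithium plus cyclobutenedione); C1–C7 (Negishi coupling with 1,1-dibromoethene); C4–CH3 (MeLi on a squarate); C7–C8 (acetylide plus Weinreb amide).
2. Enabling feature: ring A carries four contiguous carbons C2(OAc), C3(O), C4(CH3), C5(O) that map onto the acetoxy carbon, the alkoxy carbon, the methyl carbon and the carbonyl carbon of a 3-alkoxy-2-methylcyclobutenone; only C1 and C6 are missing, and they are the vinyl unit of a diene attached through C7.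
3. Forward order: the C8 side chain is built linearly to a 2-bromo-1,3-diene, joined to the four-membered ring with the O2 acetate set in the same flask, ring A is formed by thermal ring expansion, and the angelate is attached once the arene exists.
4. Stereochemistry: C8 (S) comes from Noyori transfer hydrogenation of an ynone with the (S,S)-catalyst and is not touched afterwards; the Z alkene of the ester comes from angelic acid.
5. Protecting groups: O3 4-methoxybenzyl (from the squarate), O8 triethylsilyl, O5 tert-butyldimethylsilyl (added after ring A is formed).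

Key step: step 12

Numbering used: ring A is C1–C6 with the side chain on C1, OAc on C2, OH on C3, CH3 on C4, OH on C5 and H on C6; C7 is the methylidene-bearing carbon, C8 the carbinol carbon (S); O2, O3, O5, O8 are the oxygens on those carbons.

Assumption: the (S,S)-configured ruthenium catalyst reduces ynone 14 with the same facial sense as simpler 1-silylalk-1-yn-3-ones and gives the S carbinol; if the sense were opposite, the (R,R)-catalyst would be used.

**Route**

Step 1
Reactants: 1 squaric acid (3,4-dihydroxycyclobut-3-ene-1,2-dione)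
Product: 2 disilver squarate (Ag2C4O4)
Conditions: AgNO3 (2.05 equiv), H2O, rt, dark; filter, dry in vacuo
Reagents that add atoms: silver nitrate, [Ag+].[O-][N+](=O)[O-]
Why: Salt metathesis; the sparingly soluble disilver salt of this strong vinylogous acid should precipitate and serves as an O-nucleophile for alkylation without added acid.

Step 2
Reactants: 2 disilver squarate; 3 4-methoxybenzyl chloride
Product: 4 3,4-bis[(4-methoxybenzyl)oxy]cyclobut-3-ene-1,2-dione
Conditions: 3 (2.2 equiv), Et2O, 4 Å sieves, rt, dark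
Reagents that add atoms: none
Why: O-Alkylation of a silver salt by a reactive benzylic chloride, driven by precipitation of AgCl, is the classical neutral entry to squarate diesters and should spare the acid-labile benzylic ester groups.

Step 3
Reactants: 4 3,4-bis[(4-methoxybenzyl)oxy]cyclobut-3-ene-1,2-dione
Product: 7 3-[(4-methoxybenzyl)oxy]-4-methylcyclobut-3-ene-1,2-dione, via lithium alkoxide 5 (not isolated), via trifluoroacetate 6 (not isolated)
Conditions: MeLi (1.05 equiv), THF, −78 °C; (CF3CO)2O (1.2 equiv), −78 °C; aq. NH4Cl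
Reagents that add atoms: methyllithium, [Li]C
Why: 1,2-Addition of MeLi to one carbonyl of the symmetric squarate, followed by trifluoroacetylation and ionisation of the carbinol oxygen with loss of the benzyloxy group from the carbon that becomes the new carbonyl, is the standard squarate-to-3-alkoxy-4-alkylcyclobutenedione transposition.

Step 4
Reactants: 8 4-methylpent-3-enoic acid
Product: 10 N-methoxy-N,4-dimethylpent-3-enamide, via acyl imidazole 9 (not isolated)
Conditions: 1,1'-carbonyldiimidazole, CH2Cl2, 0 °C → rt; MeNH(OMe)·HCl, rt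
Reagents that add atoms: N,O-dimethylhydroxylamine hydrochloride, CNOC.Cl
Why: Amide formation through the acyl imidazole runs under near-neutral conditions, so the β,γ-alkene should not move into conjugation.

Step 5
Reactants: 10 N-methoxy-N,4-dimethylpent-3-enamide; 11 trimethylsilylacetylene
Product: 14 6-methyl-1-(trimethylsilyl)hept-5-en-1-yn-3-one, via lithium acetylide 12 (not isolated), via tetrahedral adduct 13 (not isolated)
Conditions: 11, n-BuLi, THF, −78 °C; 10, −78 → −20 °C; cold 1 M HCl
Reagents that add atoms: none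
Why: Weinreb ketone synthesis; the chelated adduct 13 resists a second addition and collapses to the ynone only on acidic quench.

Step 6
Reactants: 14 6-methyl-1-(trimethylsilyl)hept-5-en-1-yn-3-one
Product: 15 (S)-6-methyl-1-(trimethylsilyl)hept-5-en-1-yn-3-ol
Conditions: Ru(p-cymene)[(S,S)-TsNCHPhCHPhNH] (2 mol %), i-PrOH, rt
Reagents that add atoms: none
Why: Noyori asymmetric transfer hydrogenation of an alkynyl ketone; the (S,S)-ligand directs hydride to the carbonyl face that gives the S carbinol (C8), with the alkyne as the π-substituent in the hydride-transfer transition state, and the base-free catalyst should not enolise the β,γ-unsaturated ketone.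

Step 7
Reactants: 15 (S)-6-methyl-1-(trimethylsilyl)hept-5-en-1-yn-3-ol
Product: 16 (S)-6-methylhept-5-en-1-yn-3-ol
Conditions: K2CO3 (0.2 equiv), MeOH, rt
Reagents that add atoms: none
Why: Base-catalysed methanolysis of the alkynyl C–Si bond (protodesilylation) frees the terminal alkyne without touching the carbinol centre.

Step 8
Reactants: 16 (S)-6-methylhept-5-en-1-yn-3-ol
Product: 17 (S)-triethyl[(6-methylhept-5-en-1-yn-3-yl)oxy]silane
Conditions: Et3SiCl, imidazole, CH2Cl2, 0 °C
Reagents that add atoms: chlorotriethylsilane, CC[Si](Cl)(CC)CC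
Why: Routine silylation; the triethylsilyl ether tolerates organolithium reagents at −78 °C and is later cleaved by dilute acid in the presence of an aryl silyl ether and an aryl acetate.

Step 9
Reactants: 17 (S)-triethyl[(6-methylhept-5-en-1-yn-3-yl)oxy]silane
Product: 18 (S)-triethyl{[6-methyl-2-(tributylstannyl)hepta-1,5-dien-3-yl]oxy}silane
Conditions: Bu3SnH (2 equiv), Mo(CO)3(CNtBu)3 (3 mol %), hydroquinone (cat.), THF, 55 °C
Reagents that add atoms: tributyltin hydride, CCCC[SnH](CCCC)CCCC
Why: Molybdenum-catalysed hydrostannation of a propargylic ether places tin on the internal, oxygen-proximal alkyne carbon by syn addition, and the radical inhibitor suppresses the pathway to the terminal stannane.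

Step 10
Reactants: 18 (S)-triethyl{[6-methyl-2-(tributylstannyl)hepta-1,5-dien-3-yl]oxy}silane
Product: 21 (S)-[(2-bromo-7-methyl-3-methylideneocta-1,6-dien-4-yl)oxy]triethylsilane, via alkenyllithium 19 (not isolated), via alkenylzinc bromide 20 (not isolated)
Conditions: n-BuLi, THF, −78 °C; ZnBr2, −78 → 0 °C; CH2=CBr2 (4 equiv), Pd(PPh3)4 (5 mol %), 0 °C → rt
Reagents that add atoms: 1,1-dibromoethene, C=C(Br)Br
Why: Tin–lithium exchange and transmetalation give an alkenylzinc for Negishi coupling, and with the geminal dibromide in excess zerovalent palladium should insert into it faster than into the more hindered 2-bromodiene product, so one C–Br bond is replaced and the other is kept.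

Step 11
Reactants: 21 (S)-[(2-bromo-7-methyl-3-methylideneocta-1,6-dien-4-yl)oxy]triethylsilane; 7 3-[(4-methoxybenzyl)oxy]-4-methylcyclobut-3-ene-1,2-dione
Product: 24 2-[(4-methoxybenzyl)oxy]-3-methyl-1-[(4S)-7-methyl-3-methylidene-4-(triethylsilyloxy)octa-1,6-dien-2-yl]-4-oxocyclobut-2-en-1-yl acetate (both epimers at ring C1), via dienyllithium 22 (not isolated), via lithium alkoxide 23 (not isolated)
Conditions: t-BuLi (2.05 equiv), Et2O, −78 °C; 7 in THF, −78 °C; Ac2O (3 equiv), −78 → 0 °C
Reagents that add atoms: acetic anhydride, CC(=O)OC(C)=O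
Why: Bromine–lithium exchange in ether at −78 °C (where silyl migration from O8 to carbon is slow), 1,2-addition to the ketone carbonyl next to the benzyloxy-bearing carbon (the other carbonyl is a deactivated vinylogous ester) and in situ O-acylation of the tertiary alkoxide put the acetyl group on the future O2 only; the new ring stereocentre forms without control and is destroyed in step 12.

Step 12
Reactants: 24 the 4-acetoxy-4-dienylcyclobutenone (either epimer)
Product: 27 4-hydroxy-2-[(4-methoxybenzyl)oxy]-3-methyl-6-[(3S)-6-methyl-3-(triethylsilyloxy)hepta-1,5-dien-2-yl]phenyl acetate, via dienylketene 25 (not isolated), via cyclohexadienone 26 (not isolated)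
Conditions: toluene (0.02 M, degassed), 110 °C
Reagents that add atoms: none
Why: Heating opens the cyclobutenone by conrotatory 4π cleavage of the bond between the carbonyl carbon and the acetoxy carbon to give dienylketene 25, whose ketene carbon and the CH2 terminus of the vinyl group on the acetoxy carbon join in a disrotatory 6π electrocyclisation (new C5–C6 bond), and enolisation of dienone 26 delivers the C5 phenol. The closest known reaction type is the Moore ring expansion of 4-alkenyl-4-oxycyclobutenones to hydroquinone derivatives. Ring A closes as a six-membered carbocycle by this thermal 6π closure of a cis-hexatriene, and only the vinyl group bonded directly to the acetoxy carbon lies in such a triene with the ketene. No stereocentre is created: both epimers at the acetoxy carbon converge on the same arene and C8 is a spectator. The step needs the dienyl group to turn inward towards the ketene, which the preference of the oxygen substituent for outward rotation should provide, and because the opening is reversible an unproductive rotamer can only reclose. The substitution pattern was fixed by the site of addition in step 11, and the acetyl group should stay on O2 because O5 appears only on tautomerisation, para to it and out of reach.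

Step 13
Reactants: 27 the C5 phenol
Product: 28 4-[(tert-butyldimethylsilyl)oxy]-2-[(4-methoxybenzyl)oxy]-3-methyl-6-[(3S)-6-methyl-3-(triethylsilyloxy)hepta-1,5-dien-2-yl]phenyl acetate
Conditions: t-BuMe2SiCl (1.2 equiv), imidazole, DMF, 0 °C → rt
Reagents that add atoms: tert-butyldimethylsilyl chloride, CC(C)(C)[Si](C)(C)Cl
Why: Silylation of the only free hydroxyl (the C5 phenol) under weakly basic conditions that should not mobilise the aryl acetate.

Step 14
Reactants: 28 the bis-silyl ether
Product: 29 4-[(tert-butyldimethylsilyl)oxy]-6-[(3S)-3-hydroxy-6-methylhepta-1,5-dien-2-yl]-2-[(4-methoxybenzyl)oxy]-3-methylphenyl acetate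
Conditions: AcOH/THF/H2O (3:1:1), rt
Reagents that add atoms: none
Why: Acid hydrolysis cleaves the secondary alkyl triethylsilyl ether far faster than the aryl tert-butyldimethylsilyl ether and leaves the acetate, the benzyl ether and the C8 configuration untouched.

Step 15
Reactants: 29 the C8 alcohol; 30 angelic acid [(2Z)-2-methylbut-2-enoic acid]
Product: 32 (3S)-2-{2-acetoxy-5-[(tert-butyldimethylsilyl)oxy]-3-[(4-methoxybenzyl)oxy]-4-methylphenyl}-6-methylhepta-1,5-dien-3-yl (2Z)-2-methylbut-2-enoate, via mixed anhydride 31 (not isolated)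
Conditions: 30, 2,4,6-Cl3C6H2COCl, Et3N, toluene, rt; then 29, toluene, 70 °C
Reagents that add atoms: none
Why: Yamaguchi-type esterification through mixed anhydride 31 without a nucleophilic pyridine catalyst acylates hindered secondary alcohols with retention at the carbinol carbon and should keep the Z geometry of the angeloyl group.

Step 16
Reactants: 32 the protected angelate
Product: 33 (3S)-2-{2-acetoxy-5-[(tert-butyldimethylsilyl)oxy]-3-hydroxy-4-methylphenyl}-6-methylhepta-1,5-dien-3-yl (2Z)-2-methylbut-2-enoate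
Conditions: DDQ (1.3 equiv), CH2Cl2/pH 7 phosphate buffer (10:1), 0 °C
Reagents that add atoms: none
Why: Oxidative removal of the 4-methoxybenzyl ether by DDQ in wet solvent; with O2 and O5 capped the arene cannot be oxidised to a quinone, and the cold buffered medium should keep the acetyl group on O2.

Step 17
Reactants: 33 the O5 silyl ether
Product: 34 (3S)-2-(2-acetoxy-3,5-dihydroxy-4-methylphenyl)-6-methylhepta-1,5-dien-3-yl (2Z)-2-methylbut-2-enoate (CNP0147405.1)
Conditions: HF·pyridine, THF, 0 °C → rt; pH 7 buffer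
Reagents that add atoms: none
Why: Fluoride cleavage of the aryl silyl ether under mildly acidic conditions should neither hydrolyse nor shift the acetate nor isomerise the angelate, and leaves C8 (S) unchanged.

**Compound list**

1 | squaric acid | OC1=C(O)C(=O)C1=O | starting material
2 | disilver squarate (Ag2C4O4) | [Ag+].[Ag+].[O-]C1=C([O-])C(=O)C1=O | intermediate
3 | 4-methoxybenzyl chloride | COc1ccc(CCl)cc1 | starting material
4 | 3,4-bis[(4-methoxybenzyl)oxy]cyclobut-3-ene-1,2-dione | COc1ccc(COC2=C(OCc3ccc(OC)cc3)C(=O)C2=O)cc1 | intermediate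
5 | lithium 2,3-bis[(4-methoxybenzyl)oxy]-1-methyl-4-oxocyclobut-2-en-1-olate (not isolated) | [Li]OC1(C)C(OCc2ccc(OC)cc2)=C(OCc2ccc(OC)cc2)C1=O | intermediate
6 | 2,3-bis[(4-methoxybenzyl)oxy]-1-methyl-4-oxocyclobut-2-en-1-yl trifluoroacetate (not isolated) | CC1(OC(=O)C(F)(F)F)C(OCc2ccc(OC)cc2)=C(OCc2ccc(OC)cc2)C1=O | intermediate
7 | 3-[(4-methoxybenzyl)oxy]-4-methylcyclobut-3-ene-1,2-dione | CC1=C(OCc2ccc(OC)cc2)C(=O)C1=O | intermediate
8 | 4-methylpent-3-enoic acid | CC(C)=CCC(=O)O | starting material
9 | 1-(imidazol-1-yl)-4-methylpent-3-en-1-one (not isolated) | CC(C)=CCC(=O)n1ccnc1 | intermediate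
10 | N-methoxy-N,4-dimethylpent-3-enamide | CC(C)=CCC(=O)N(C)OC | intermediate
11 | trimethylsilylacetylene | C#C[Si](C)(C)C | starting material
12 | lithium (trimethylsilyl)acetylide (not isolated) | [Li]C#C[Si](C)(C)C | intermediate
13 | lithium alkoxide of the tetrahedral adduct of 12 and 10 (not isolated) | CC(C)=CCC(O[Li])(C#C[Si](C)(C)C)N(C)OC | intermediate
14 | 6-methyl-1-(trimethylsilyl)hept-5-en-1-yn-3-one | CC(C)=CCC(=O)C#C[Si](C)(C)C | intermediate
15 | (S)-6-methyl-1-(trimethylsilyl)hept-5-en-1-yn-3-ol | C[Si](C)(C)C#C[C@H](CC=C(C)C)O | intermediate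
16 | (S)-6-methylhept-5-en-1-yn-3-ol | C#C[C@H](CC=C(C)C)O | intermediate
17 | (S)-triethyl[(6-methylhept-5-en-1-yn-3-yl)oxy]silane | C#C[C@H](CC=C(C)C)O[Si](CC)(CC)CC | intermediate
18 | (S)-triethyl{[6-methyl-2-(tributylstannyl)hepta-1,5-dien-3-yl]oxy}silane | CCCC[Sn](CCCC)(CCCC)C(=C)[C@H](CC=C(C)C)O[Si](CC)(CC)CC | intermediate
19 | [(3S)-6-methyl-3-(triethylsilyloxy)hepta-1,5-dien-2-yl]lithium (not isolated) | [Li]C(=C)[C@H](CC=C(C)C)O[Si](CC)(CC)CC | intermediate
20 | bromo[(3S)-6-methyl-3-(triethylsilyloxy)hepta-1,5-dien-2-yl]zinc (not isolated) | Br[Zn]C(=C)[C@H](CC=C(C)C)O[Si](CC)(CC)CC | intermediate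
21 | (S)-[(2-bromo-7-methyl-3-methylideneocta-1,6-dien-4-yl)oxy]triethylsilane | BrC(=C)C(=C)[C@H](CC=C(C)C)O[Si](CC)(CC)CC | intermediate
22 | [(4S)-7-methyl-3-methylidene-4-(triethylsilyloxy)octa-1,6-dien-2-yl]lithium (not isolated) | [Li]C(=C)C(=C)[C@H](CC=C(C)C)O[Si](CC)(CC)CC | intermediate
23 | lithium 2-[(4-methoxybenzyl)oxy]-3-methyl-1-[(4S)-7-methyl-3-methylidene-4-(triethylsilyloxy)octa-1,6-dien-2-yl]-4-oxocyclobut-2-en-1-olate (not isolated) | CC1=C(OCc2ccc(OC)cc2)C(O[Li])(C(=C)C(=C)[C@H](CC=C(C)C)O[Si](CC)(CC)CC)C1=O | intermediate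
24 | 2-[(4-methoxybenzyl)oxy]-3-methyl-1-[(4S)-7-methyl-3-methylidene-4-(triethylsilyloxy)octa-1,6-dien-2-yl]-4-oxocyclobut-2-en-1-yl acetate (both epimers at ring C1) | CC1=C(OCc2ccc(OC)cc2)C(OC(C)=O)(C(=C)C(=C)[C@H](CC=C(C)C)O[Si](CC)(CC)CC)C1=O | intermediate
25 | dienylketene O=C=C(CH3)–C(OPMB)=C(OAc)–dienyl with the dienyl group cis to the ketene-bearing carbon (not isolated) | O=C=C(C)/C(OCc1ccc(OC)cc1)=C(/OC(C)=O)C(=C)C(=C)[C@H](CC=C(C)C)O[Si](CC)(CC)CC | intermediate
26 | 6-[(4-methoxybenzyl)oxy]-5-methyl-2-[(3S)-6-methyl-3-(triethylsilyloxy)hepta-1,5-dien-2-yl]-4-oxocyclohexa-1,5-dien-1-yl acetate (not isolated) | O=C1CC(C(=C)[C@H](CC=C(C)C)O[Si](CC)(CC)CC)=C(OC(C)=O)C(OCc2ccc(OC)cc2)=C1C | intermediate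
27 | 4-hydroxy-2-[(4-methoxybenzyl)oxy]-3-methyl-6-[(3S)-6-methyl-3-(triethylsilyloxy)hepta-1,5-dien-2-yl]phenyl acetate | CC(=O)Oc1c(OCc2ccc(OC)cc2)c(C)c(O)cc1C(=C)[C@H](CC=C(C)C)O[Si](CC)(CC)CC | intermediate
28 | 4-[(tert-butyldimethylsilyl)oxy]-2-[(4-methoxybenzyl)oxy]-3-methyl-6-[(3S)-6-methyl-3-(triethylsilyloxy)hepta-1,5-dien-2-yl]phenyl acetate | CC(=O)Oc1c(OCc2ccc(OC)cc2)c(C)c(O[Si](C)(C)C(C)(C)C)cc1C(=C)[C@H](CC=C(C)C)O[Si](CC)(CC)CC | intermediate
29 | 4-[(tert-butyldimethylsilyl)oxy]-6-[(3S)-3-hydroxy-6-methylhepta-1,5-dien-2-yl]-2-[(4-methoxybenzyl)oxy]-3-methylphenyl acetate | CC(=O)Oc1c(OCc2ccc(OC)cc2)c(C)c(O[Si](C)(C)C(C)(C)C)cc1C(=C)[C@H](CC=C(C)C)O | intermediate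
30 | angelic acid [(2Z)-2-methylbut-2-enoic acid] | C/C=C(/C)C(=O)O | starting material
31 | (2Z)-2-methylbut-2-enoic 2,4,6-trichlorobenzoic anhydride (not isolated) | C/C=C(/C)C(=O)OC(=O)c1c(Cl)cc(Cl)cc1Cl | intermediate
32 | (3S)-2-{2-acetoxy-5-[(tert-butyldimethylsilyl)oxy]-3-[(4-methoxybenzyl)oxy]-4-methylphenyl}-6-methylhepta-1,5-dien-3-yl (2Z)-2-methylbut-2-enoate | CC(=O)Oc1c(OCc2ccc(OC)cc2)c(C)c(O[Si](C)(C)C(C)(C)C)cc1C(=C)[C@H](CC=C(C)C)OC(=O)/C(C)=C\C | intermediate
33 | (3S)-2-{2-acetoxy-5-[(tert-butyldimethylsilyl)oxy]-3-hydroxy-4-methylphenyl}-6-methylhepta-1,5-dien-3-yl (2Z)-2-methylbut-2-enoate | CC(=O)Oc1c(O)c(C)c(O[Si](C)(C)C(C)(C)C)cc1C(=C)[C@H](CC=C(C)C)OC(=O)/C(C)=C\C | intermediate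
34 | (3S)-2-(2-acetoxy-3,5-dihydroxy-4-methylphenyl)-6-methylhepta-1,5-dien-3-yl (2Z)-2-methylbut-2-enoate (CNP0147405.1) | C=C(c1cc(O)c(C)c(O)c1OC(C)=O)[C@H](CC=C(C)C)OC(=O)/C(C)=C\C | target

**Step count and risks**

Total: 17 steps. Longest linear sequence: 14 steps (steps 4–17, from 4-methylpent-3-enoic acid); the dione 7 is made in 3 steps (steps 1–3) and joins at step 11.

Steps most likely to fail:

Step 12. The acetoxy group is a weaker donor than hydroxy, alkoxy or silyloxy, so the ring opening may not direct the dienyl group inward cleanly, and at 110 °C the cross-conjugated diene may oligomerise before the 6π closure drains the equilibrium. Fallback: setting out from the lithium alkoxide 23 of step 11, quenching with aqueous NH4Cl instead of Ac2O should give the 4-hydroxycyclobutenone F1. Heating in toluene (the classical hydroxy variant of the ring expansion, under argon) should give the hydroquinone F2. Silylation of the unhindered O5 hydroxyl (t-BuMe2SiCl, imidazole, 0 °C) should give the monosilyl ether F3, and acetylation of the remaining hindered O2 hydroxyl (Ac2O, Et3N, DMAP) comes back to the route at 28.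

Step 11. Three events share one flask: the dienyllithium may suffer silyl migration from O8 to carbon, may add through its remote methylene terminus to give an allenyl carbinol, or the hindered tertiary alkoxide may be acylated incompletely. Fallback: setting out from alkyne 17, deprotonation with n-BuLi gives the lithium acetylide F4, addition to dione 7 gives the alkoxide F5, and trapping with Ac2O gives the 4-alkynyl acetate F6. Enyne cross-metathesis with ethylene (second-generation Grubbs catalyst, RuCl2(=CHPh)(H2IMes)(PCy3), 1 atm ethylene, toluene, 40–60 °C) then turns the alkyne into the 2,3-disubstituted butadiene and comes back to the route at 24. This path also bypasses steps 9 and 10, should mono-coupling with 1,1-dibromoethene prove unselective.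

Step 15. Activation of angelic acid may isomerise the Z alkene to the E (tigloyl) isomer, and slow acylation of the hindered alcohol may let the neighbouring aryl acetate shift to O8. Fallback: setting out from alcohol 29, esterification with 2-[bis(2,2,2-trifluoroethoxy)phosphoryl]propanoic acid (DCC, cat. DMAP, CH2Cl2, 0 °C) gives the phosphonate ester F7. Still–Gennari olefination with acetaldehyde (KN(SiMe3)2, 18-crown-6, THF, −78 °C) then builds the Z trisubstituted alkene on the ester and comes back to the route at 32.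

**Further compounds**

F1 | step 12 | 4-hydroxy-3-[(4-methoxybenzyl)oxy]-2-methyl-4-[(4S)-7-methyl-3-methylidene-4-(triethylsilyloxy)octa-1,6-dien-2-yl]cyclobut-2-en-1-one | CC1=C(OCc2ccc(OC)cc2)C(O)(C(=C)C(=C)[C@H](CC=C(C)C)O[Si](CC)(CC)CC)C1=O
F2 | step 12 | 3-[(4-methoxybenzyl)oxy]-2-methyl-5-[(3S)-6-methyl-3-(triethylsilyloxy)hepta-1,5-dien-2-yl]benzene-1,4-diol | Cc1c(O)cc(C(=C)[C@H](CC=C(C)C)O[Si](CC)(CC)CC)c(O)c1OCc1ccc(OC)cc1
F3 | step 12 | 4-[(tert-butyldimethylsilyl)oxy]-2-[(4-methoxybenzyl)oxy]-3-methyl-6-[(3S)-6-methyl-3-(triethylsilyloxy)hepta-1,5-dien-2-yl]phenol | Oc1c(OCc2ccc(OC)cc2)c(C)c(O[Si](C)(C)C(C)(C)C)cc1C(=C)[C@H](CC=C(C)C)O[Si](CC)(CC)CC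
F4 | step 11 | [(3S)-6-methyl-3-(triethylsilyloxy)hept-5-en-1-yn-1-yl]lithium | [Li]C#C[C@H](CC=C(C)C)O[Si](CC)(CC)CC
F5 | step 11 | lithium 2-[(4-methoxybenzyl)oxy]-3-methyl-1-[(3S)-6-methyl-3-(triethylsilyloxy)hept-5-en-1-yn-1-yl]-4-oxocyclobut-2-en-1-olate | CC1=C(OCc2ccc(OC)cc2)C(O[Li])(C#C[C@H](CC=C(C)C)O[Si](CC)(CC)CC)C1=O
F6 | step 11 | 2-[(4-methoxybenzyl)oxy]-3-methyl-1-[(3S)-6-methyl-3-(triethylsilyloxy)hept-5-en-1-yn-1-yl]-4-oxocyclobut-2-en-1-yl acetate | CC1=C(OCc2ccc(OC)cc2)C(OC(C)=O)(C#C[C@H](CC=C(C)C)O[Si](CC)(CC)CC)C1=O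
F7 | step 15 | (3S)-2-{2-acetoxy-5-[(tert-butyldimethylsilyl)oxy]-3-[(4-methoxybenzyl)oxy]-4-methylphenyl}-6-methylhepta-1,5-dien-3-yl 2-[bis(2,2,2-trifluoroethoxy)phosphoryl]propanoate | CC(=O)Oc1c(OCc2ccc(OC)cc2)c(C)c(O[Si](C)(C)C(C)(C)C)cc1C(=C)[C@H](CC=C(C)C)OC(=O)C(C)P(=O)(OCC(F)(F)F)OCC(F)(F)F
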